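**Plan**
- Retrosynthesis: the top C3–OH is traced back to a C3–B bond. Ring C of the top unit is then cut at O1–C2 and C3–C4, next the bond between the carbinol carbon (top C4) and middle C6, and last the interflavan bond middle C4–bottom C6.
- Enabling feature: top O1 and top C4 are both attached to ring A (at C8a and C4a), and C2–C3 is a two-carbon unit with trans substituents. Ring C therefore unravels into the heterodiene O=C8a–C4a=C4 of an ortho-quinone methide and an E-alkene.
- Forward: the middle unit (from (+)-catechin) and the bottom unit (from (−)-epicatechin), both bromine-capped at C8, are joined 4→6 by a Lewis-acid flavan coupling. Middle C6 is iodinated, magnesiated and added to a dibrominated salicylaldehyde. Ring C of the top unit closes last, followed by C–B oxidation and global hydrogenolysis.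
- Stereochemistry: C2 and C3 of the middle and bottom units come from the chiral pool. Middle C4 is set by attack trans to the 3-benzyloxy group. Top C4 is set by a chiral Brønsted acid, top C3 and C2 by endo approach and the E-alkene geometry, and the C3–O bond by stereoretentive oxidation.

Key step: step 14

Remark: each unit carries flavan numbering (O1, C2, C3, C4, C4a, C5–C8, C8a); "top", "middle" and "bottom" run from the chain-extending catechin to the terminal epicatechin.

Assumption: the enantiomer of the chiral acid is taken to be the one that leaves open the methide face leading to the catechin-type top unit.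

**Step 1**
Reactants: 1 (−)-epicatechin
Product: 2 5,7,3',4'-tetra-O-benzyl-(−)-epicatechin (2R,3R; 3-OH free)
Conditions: BnBr (4.4 equiv), K2CO3, DMF, 0 °C to rt
Reagents that add atoms: benzyl bromide, BrCc1ccccc1
Why: Williamson etherification in which K2CO3 deprotonates only the four phenols, so the secondary 3-OH stays free and neither stereocentre is touched at this temperature.

**Step 2**
Reactants: 2 5,7,3',4'-tetra-O-benzyl-(−)-epicatechin
Product: 3 3,5,7,3',4'-penta-O-benzyl-(−)-epicatechin
Conditions: NaH, BnBr, DMF, 0 °C to rt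
Reagents that add atoms: benzyl bromide, BrCc1ccccc1
Why: Williamson etherification of the remaining secondary alcohol after deprotonation with NaH, so that no acidic OH interferes with the later Lewis-acid and Grignard steps.

**Step 3**
Reactants: 3 3,5,7,3',4'-penta-O-benzyl-(−)-epicatechin
Product: 4 8-bromo-3,5,7,3',4'-penta-O-benzyl-(−)-epicatechin (bottom unit, C6–H free)
Conditions: NBS (1.0 equiv), CH2Cl2, −78 °C to −20 °C, dark
Reagents that add atoms: N-bromosuccinimide, O=C1CCC(=O)N1Br
Why: electrophilic aromatic bromination, in which C8 is the most nucleophilic ring A carbon of a 5,7-dialkoxyflavan, so one equivalent of NBS caps C8 and leaves C6 as the only nucleophilic ring A site.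

**Step 4**
Reactants: 5 (+)-catechin
Product: 6 5,7,3',4'-tetra-O-benzyl-(+)-catechin (2R,3S; 3-OH free)
Conditions: BnBr (4.4 equiv), K2CO3, DMF, 0 °C to rt
Reagents that add atoms: benzyl bromide, BrCc1ccccc1
Why: Williamson etherification of the four phenols only, as in step 1, with both stereocentres untouched.

**Step 5**
Reactants: 6 5,7,3',4'-tetra-O-benzyl-(+)-catechin
Product: 7 (2R,3S,4S)-5,7,3',4'-tetra-O-benzyl-4-(2-ethoxyethoxy)catechin (4-alkoxy group cis to the 3-OH, trans to the C2 aryl group)
Conditions: DDQ (2 equiv), 2-ethoxyethanol (5 equiv), CH2Cl2, rt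
Reagents that add atoms: 2-ethoxyethanol, CCOCCO
Why: oxidative benzylic C–H functionalisation in which DDQ abstracts hydride from C4, the cation stabilised by O1 and the 5- and 7-benzyloxy groups is trapped by the alcohol on the face away from the C2 aryl group, and the new C4 centre is of no consequence because it is ionised again in step 8.

**Step 6**
Reactants: 7 (2R,3S,4S)-5,7,3',4'-tetra-O-benzyl-4-(2-ethoxyethoxy)catechin
Product: 8 (2R,3S,4S)-3,5,7,3',4'-penta-O-benzyl-4-(2-ethoxyethoxy)catechin
Conditions: NaH, BnBr, DMF, 0 °C to rt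
Reagents that add atoms: benzyl bromide, BrCc1ccccc1
Why: Williamson etherification of the 3-OH under basic conditions that leave the acid-labile 4-alkoxy group untouched.

**Step 7**
Reactants: 8 (2R,3S,4S)-3,5,7,3',4'-penta-O-benzyl-4-(2-ethoxyethoxy)catechin
Product: 9 (2R,3S,4S)-8-bromo-3,5,7,3',4'-penta-O-benzyl-4-(2-ethoxyethoxy)catechin (middle-unit electrophile)
Conditions: NBS (1.05 equiv), CH2Cl2, −40 °C to 0 °C, dark
Reagents that add atoms: N-bromosuccinimide, O=C1CCC(=O)N1Br
Why: electrophilic aromatic bromination at C8 as in step 3, the bromine serving as a cap that keeps the ionised unit from being attacked at its own C8 in step 8.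

**Step 8**
Reactants: 9 (2R,3S,4S)-8-bromo-3,5,7,3',4'-penta-O-benzyl-4-(2-ethoxyethoxy)catechin; 4 8-bromo-3,5,7,3',4'-penta-O-benzyl-(−)-epicatechin
Product: 10 8-bromo-penta-O-benzylcatechin-(4α→6)-8-bromo-penta-O-benzylepicatechin (middle unit 2R,3S with the C4–aryl bond trans to the 3-benzyloxy group; bottom unit 2R,3R; middle C6–H free)
Conditions: 4 (3 equiv, excess recovered), Me3SiOSO2CF3 (0.3 equiv), 4 Å molecular sieves, CH2Cl2, −78 °C to −30 °C; then Et3N
Reagents that add atoms: none
Why: Lewis-acid-mediated Friedel–Crafts flavan coupling in which the silyl triflate ionises the 4-alkoxy group of 9 and C6 of 4, its only free ring A carbon, attacks the C4 cation trans to the 3-benzyloxy group (the usual outcome for catechin-derived electrophiles), while the excess of 4 suppresses self-condensation of 9 through its own C6.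

**Step 9**
Reactants: 10 8-bromo-penta-O-benzylcatechin-(4α→6)-8-bromo-penta-O-benzylepicatechin
Product: 11 6-iodo derivative of 10 (iodine on middle C6)
Conditions: NIS (1.3 equiv), CF3CO2H (0.1 equiv), CH2Cl2–MeCN, 0 °C, dark
Reagents that add atoms: N-iodosuccinimide, O=C1CCC(=O)N1I
Why: electrophilic aromatic iodination at middle C6, the only unsubstituted ring A carbon left in 10, the four catechol-type rings B being far less nucleophilic than a phloroglucinol-type ring.

**Step 10**
Reactants: 12 2,4,6-trihydroxybenzaldehyde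
Product: 13 4,6-bis(benzyloxy)-2-hydroxybenzaldehyde
Conditions: BnBr (2.05 equiv), K2CO3, DMF, rt
Reagents that add atoms: benzyl bromide, BrCc1ccccc1
Why: Williamson etherification in which the 4-OH and one ortho OH are alkylated while the last ortho OH, held in a hydrogen bond to the formyl group, stays free.

**Step 11**
Reactants: 13 4,6-bis(benzyloxy)-2-hydroxybenzaldehyde
Product: 14 4,6-bis(benzyloxy)-3,5-dibromo-2-hydroxybenzaldehyde
Conditions: NBS (2.1 equiv), MeCN, 0 °C to rt
Reagents that add atoms: N-bromosuccinimide, O=C1CCC(=O)N1Br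
Why: electrophilic aromatic bromination of both free ring carbons, so that no regiochemical question arises, the bromines capping the future top ring A against Friedel–Crafts side reactions and twisting the benzyloxy groups out of conjugation, which should make the later quinone methide more electrophilic.

**Step 12**
Reactants: 15 3,4-bis(benzyloxy)benzaldehyde
Product: 16 (E)-2-[2-(3,4-bis(benzyloxy)phenyl)ethenyl]-4,4,5,5-tetramethyl-1,3,2-dioxaborolane
Conditions: bis(pinacolboryl)methane (1.2 equiv), lithium 2,2,6,6-tetramethylpiperidide (1.2 equiv), THF, 0 °C; then 15, −78 °C to rt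
Reagents that add atoms: bis(4,4,5,5-tetramethyl-1,3,2-dioxaborolan-2-yl)methane, CC1(C)OB(CB2OC(C)(C)C(C)(C)O2)OC1(C)C
Why: boron-Wittig olefination in which the lithiated geminal bis(boronate) adds to the aldehyde and syn elimination of the boron–oxygen unit gives the trans-alkenylboronate, the E geometry being what later translates into the 2,3-trans relationship.

**Step 13**
Reactants: 11 6-iodo dimer; 14 4,6-bis(benzyloxy)-3,5-dibromo-2-hydroxybenzaldehyde
Product: 19 diaryl carbinol in which the future top C4 carries OH plus the 4,6-bis(benzyloxy)-3,5-dibromo-2-hydroxyphenyl ring plus middle C6 (mixture of carbinol epimers), via arylmagnesium chloride 17 (not isolated), via sodium phenoxide 18 (not isolated)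
Conditions: 11, (CH3)2CHMgCl·LiCl (1.1 equiv), THF, −15 °C to 0 °C; separately 14 (1.5 equiv), NaH, THF, 0 °C; combine at −20 °C to rt; aq. NH4Cl; rapid filtration through Et3N-washed silica
Reagents that add atoms: none
Why: iodine–magnesium exchange takes place at the aryl iodide much faster than at the aryl bromides, and the resulting aryl Grignard reagent adds to the formyl group of the pre-formed phenoxide 18 (Grignard addition) to give the carbinol as a mixture of epimers whose new centre is erased in step 14.

**Step 14**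
Reactants: 19 diaryl carbinol; 16 (E)-styrylboronate
Product: 21 protected trimer with a pinacol boronate on top C3 (top unit 2,3-trans-3,4-trans: C2 aryl and C4 middle unit cis to each other, boron trans to both), via ortho-quinone methide 20 (not isolated)
Conditions: 16 (3 equiv), 1,1,1-trifluoro-N-[4-oxido-2,6-bis(2,4,6-triisopropylphenyl)dinaphtho[2,1-d:1',2'-f][1,3,2]dioxaphosphepin-4-yl]methanesulfonamide (10 mol%, in the antipode that leads to 21), 4 Å molecular sieves, toluene–CH2Cl2, −20 °C to rt
Reagents that add atoms: none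
Why: Proposed new method: the chiral acid protonates the benzylic hydroxyl of 19, water leaves, and the top ring A, the only ring with a free ortho phenol, becomes quinone methide 20 hydrogen-bonded to the chiral anion, after which the boron-bearing carbon of 16 bonds to the methide carbon (C4) and the phenol oxygen closes onto the aryl-bearing carbon (C2), whose developing positive charge is stabilised by the para-benzyloxy group and by hyperconjugation with the C–B bond. The closest known reaction type is the chiral Brønsted-acid-catalysed inverse-demand hetero-Diels–Alder reaction of quinone methides from ortho-hydroxybenzhydrols with styrenes and β-substituted styrenes to give 2,4-cis-chromans; new are the alkenylboronate as dienophile and the hindered, fully oxygenated methide. Ring C of the top unit closes in a [4+2] mode, concerted but asynchronous, or in the limit as C3–C4 bond formation followed at once by O1–C2 closure of the six-membered ring. C4 is set by the face of 20 left open by the chiral counter-anion, C3 relative to C4 by endo approach of the dienophile aryl group (2,4-cis), and C2 relative to C3 by suprafacial addition to the E-alkene (2,3-trans), which together give the all-trans array. The step needs chemoselectivity for the alkene over Friedel–Crafts attack by ring A carbons and regioselectivity within the alkene: the first is secured by the bromine caps on every ring A carbon of 19 and 21, the second by the benzylic stabilisation that forces boron to C3.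

**Step 15**
Reactants: 21 C3-borylated protected trimer
Product: 22 protected trimer with free top 3-OH (top unit 2R,3S catechin-type, 4α-linked)
Conditions: NaBO3·4H2O (5 equiv), THF–H2O, rt
Reagents that add atoms: sodium perborate tetrahydrate, [Na+].[O-]OB=O.O.O.O.O
Why: oxidation of the alkylboronate with perborate proceeds by 1,2-migration of carbon from boron to oxygen with retention, so the C3 hydroxyl ends up trans to both neighbouring aryl groups, as in the hydroboration–oxidation of flav-3-enes.

**Step 16**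
Reactants: 22 protected trimer with free top 3-OH
Product: 23 catechin-(4α→6)-catechin-(4α→6)-epicatechin (target)
Conditions: H2 (1 atm), Pd(OH)2 on carbon, Et3N (4.4 equiv), THF–MeOH–H2O, rt
Reagents that add atoms: none
Why: catalytic hydrogenolysis should cleave the fourteen benzyl ethers and the four aryl C–Br bonds in one operation, triethylamine taking up the HBr so that the acid-labile interflavan bonds and the stereocentres are not disturbed.

**Compound list**
1 | (−)-epicatechin (2R,3R) | O[C@@H]1Cc2c(O)cc(O)cc2O[C@@H]1c1ccc(O)c(O)c1 | starting material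
2 | 5,7,3',4'-tetra-O-benzyl-(−)-epicatechin | O[C@@H]1Cc2c(OCc9ccccc9)cc(OCc9ccccc9)cc2O[C@@H]1c1ccc(OCc9ccccc9)c(OCc9ccccc9)c1 | intermediate
3 | 3,5,7,3',4'-penta-O-benzyl-(−)-epicatechin | c9ccccc9CO[C@@H]1Cc2c(OCc9ccccc9)cc(OCc9ccccc9)cc2O[C@@H]1c1ccc(OCc9ccccc9)c(OCc9ccccc9)c1 | intermediate
4 | 8-bromo-3,5,7,3',4'-penta-O-benzyl-(−)-epicatechin | c9ccccc9CO[C@@H]1Cc2c(OCc9ccccc9)cc(OCc9ccccc9)c(Br)c2O[C@@H]1c1ccc(OCc9ccccc9)c(OCc9ccccc9)c1 | intermediate
5 | (+)-catechin (2R,3S) | O[C@H]1Cc2c(O)cc(O)cc2O[C@@H]1c1ccc(O)c(O)c1 | starting material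
6 | 5,7,3',4'-tetra-O-benzyl-(+)-catechin | O[C@H]1Cc2c(OCc9ccccc9)cc(OCc9ccccc9)cc2O[C@@H]1c1ccc(OCc9ccccc9)c(OCc9ccccc9)c1 | intermediate
7 | (2R,3S,4S)-5,7,3',4'-tetra-O-benzyl-4-(2-ethoxyethoxy)catechin | O[C@H]1[C@@H](OCCOCC)c2c(OCc9ccccc9)cc(OCc9ccccc9)cc2O[C@@H]1c1ccc(OCc9ccccc9)c(OCc9ccccc9)c1 | intermediate
8 | (2R,3S,4S)-3,5,7,3',4'-penta-O-benzyl-4-(2-ethoxyethoxy)catechin | c9ccccc9CO[C@H]1[C@@H](OCCOCC)c2c(OCc9ccccc9)cc(OCc9ccccc9)cc2O[C@@H]1c1ccc(OCc9ccccc9)c(OCc9ccccc9)c1 | intermediate
9 | (2R,3S,4S)-8-bromo-3,5,7,3',4'-penta-O-benzyl-4-(2-ethoxyethoxy)catechin | c9ccccc9CO[C@H]1[C@@H](OCCOCC)c2c(OCc9ccccc9)cc(OCc9ccccc9)c(Br)c2O[C@@H]1c1ccc(OCc9ccccc9)c(OCc9ccccc9)c1 | intermediate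
10 | 8-bromo-penta-O-benzylcatechin-(4α→6)-8-bromo-penta-O-benzylepicatechin | c1c(OCc9ccccc9)c(Br)c2c(c1OCc9ccccc9)[C@@H](c1c(OCc9ccccc9)c(Br)c3c(c1OCc9ccccc9)C[C@@H](OCc9ccccc9)[C@@H](c4ccc(OCc9ccccc9)c(OCc9ccccc9)c4)O3)[C@H](OCc9ccccc9)[C@@H](c4ccc(OCc9ccccc9)c(OCc9ccccc9)c4)O2 | intermediate
11 | 6-iodo derivative of 10 (iodine on middle C6) | Ic1c(OCc9ccccc9)c(Br)c2c(c1OCc9ccccc9)[C@@H](c1c(OCc9ccccc9)c(Br)c3c(c1OCc9ccccc9)C[C@@H](OCc9ccccc9)[C@@H](c4ccc(OCc9ccccc9)c(OCc9ccccc9)c4)O3)[C@H](OCc9ccccc9)[C@@H](c4ccc(OCc9ccccc9)c(OCc9ccccc9)c4)O2 | intermediate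
12 | 2,4,6-trihydroxybenzaldehyde | O=Cc1c(O)cc(O)cc1O | starting material
13 | 4,6-bis(benzyloxy)-2-hydroxybenzaldehyde | O=Cc1c(O)cc(OCc9ccccc9)cc1OCc9ccccc9 | intermediate
14 | 4,6-bis(benzyloxy)-3,5-dibromo-2-hydroxybenzaldehyde | O=Cc1c(O)c(Br)c(OCc9ccccc9)c(Br)c1OCc9ccccc9 | intermediate
15 | 3,4-bis(benzyloxy)benzaldehyde | O=Cc1ccc(OCc2ccccc2)c(OCc2ccccc2)c1 | starting material
16 | (E)-2-[2-(3,4-bis(benzyloxy)phenyl)ethenyl]-4,4,5,5-tetramethyl-1,3,2-dioxaborolane | CC1(C)OB(/C=C/c2ccc(OCc3ccccc3)c(OCc3ccccc3)c2)OC1(C)C | intermediate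
17 | arylmagnesium chloride of the dimer (magnesium on middle C6; not isolated) | Cl[Mg]c1c(OCc9ccccc9)c(Br)c2c(c1OCc9ccccc9)[C@@H](c1c(OCc9ccccc9)c(Br)c3c(c1OCc9ccccc9)C[C@@H](OCc9ccccc9)[C@@H](c4ccc(OCc9ccccc9)c(OCc9ccccc9)c4)O3)[C@H](OCc9ccccc9)[C@@H](c4ccc(OCc9ccccc9)c(OCc9ccccc9)c4)O2 | intermediate
18 | sodium 3,5-bis(benzyloxy)-2,4-dibromo-6-formylphenolate (not isolated) | [Na+].[O-]c1c(Br)c(OCc9ccccc9)c(Br)c(OCc9ccccc9)c1C=O | intermediate
19 | diaryl carbinol of the top ring A and the capped dimer (both epimers at the carbinol carbon) | Oc1c(Br)c(OCc9ccccc9)c(Br)c(OCc9ccccc9)c1C(O)c1c(OCc9ccccc9)c(Br)c2c(c1OCc9ccccc9)[C@@H](c1c(OCc9ccccc9)c(Br)c3c(c1OCc9ccccc9)C[C@@H](OCc9ccccc9)[C@@H](c4ccc(OCc9ccccc9)c(OCc9ccccc9)c4)O3)[C@H](OCc9ccccc9)[C@@H](c4ccc(OCc9ccccc9)c(OCc9ccccc9)c4)O2 | intermediate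
20 | ortho-quinone methide of the top ring A (not isolated) | O=C1C(Br)=C(OCc9ccccc9)C(Br)=C(OCc9ccccc9)C1=Cc1c(OCc9ccccc9)c(Br)c2c(c1OCc9ccccc9)[C@@H](c1c(OCc9ccccc9)c(Br)c3c(c1OCc9ccccc9)C[C@@H](OCc9ccccc9)[C@@H](c4ccc(OCc9ccccc9)c(OCc9ccccc9)c4)O3)[C@H](OCc9ccccc9)[C@@H](c4ccc(OCc9ccccc9)c(OCc9ccccc9)c4)O2 | intermediate
21 | protected trimer with a pinacol boronate on top C3 (top unit all-trans, 6,8-dibromo) | c9ccccc9COc1c(Br)c(OCc9ccccc9)c2c(c1Br)O[C@H](c4ccc(OCc9ccccc9)c(OCc9ccccc9)c4)[C@@H](B5OC(C)(C)C(C)(C)O5)[C@@H]2c1c(OCc9ccccc9)c(Br)c2c(c1OCc9ccccc9)[C@@H](c1c(OCc9ccccc9)c(Br)c3c(c1OCc9ccccc9)C[C@@H](OCc9ccccc9)[C@@H](c4ccc(OCc9ccccc9)c(OCc9ccccc9)c4)O3)[C@H](OCc9ccccc9)[C@@H](c4ccc(OCc9ccccc9)c(OCc9ccccc9)c4)O2 | intermediate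
22 | protected trimer with free top 3-OH | c9ccccc9COc1c(Br)c(OCc9ccccc9)c2c(c1Br)O[C@H](c4ccc(OCc9ccccc9)c(OCc9ccccc9)c4)[C@@H](O)[C@@H]2c1c(OCc9ccccc9)c(Br)c2c(c1OCc9ccccc9)[C@@H](c1c(OCc9ccccc9)c(Br)c3c(c1OCc9ccccc9)C[C@@H](OCc9ccccc9)[C@@H](c4ccc(OCc9ccccc9)c(OCc9ccccc9)c4)O3)[C@H](OCc9ccccc9)[C@@H](c4ccc(OCc9ccccc9)c(OCc9ccccc9)c4)O2 | intermediate
23 | catechin-(4α→6)-catechin-(4α→6)-epicatechin | Oc1cc(O)c2c(c1)O[C@H](c1ccc(O)c(O)c1)[C@@H](O)[C@@H]2c1c(O)cc2c(c1O)[C@@H](c1c(O)cc3c(c1O)C[C@@H](O)[C@@H](c1ccc(O)c(O)c1)O3)[C@H](O)[C@@H](c1ccc(O)c(O)c1)O2 | target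

**Step count and risks**
Total step count: 16. Longest linear sequence: 10 steps (steps 4–9 and 13–16, from (+)-catechin).

Most likely to fail, first: step 14 (Proposed new method). The methide carbon carries a di-ortho-substituted aryl group, so the cycloaddition may be slow. Loss of boron from the β-boryl benzylic cation, 1,5-hydride transfer from a neighbouring benzyloxy CH2 to the cationic carbon, or poor facial discrimination when the catalyst and the stereogenic middle unit oppose each other could then take over. The fallback uses known chemistry and gives up the quinone methide: the top unit is taken from the chiral pool by a second Lewis-acid flavan coupling. It sets out from dimer 10, whose middle C6 is its only free ring A carbon, and a further portion of electrophile 9. Slow addition of 9 to 10 with Me3SiOSO2CF3 in CH2Cl2 at low temperature should give, again by attack trans to the 3-benzyloxy group, the fully protected trimer with an 8-bromo-penta-O-benzylcatechin top unit F1. Hydrogenolysis of F1 under the conditions of step 16 removes fifteen benzyl groups and three bromines, and the sequence comes back to the route at the target 23.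

Second: step 8. Ionised 9 may condense with itself through its own unsubstituted C6 while the bromine-deactivated, doubly flanked C6 of 4 attacks only sluggishly. The fallback sets out from 9 and iodinates it first with NIS to the 8-bromo-6-iodo electrophile F2, which has no nucleophilic ring A carbon left. Its coupling with 4 under the same silyl triflate, now free to be run with more promoter and at higher temperature without oligomerisation, gives the iodinated dimer directly and returns to the route at 11, so that step 9 falls away.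

Third: step 13. Addition of the hindered aryl Grignard reagent 17 to the electron-rich phenoxide aldehyde may remain incomplete, with protonation of 17 back to 10 or hydride transfer from the product alkoxide to excess aldehyde as the competing processes. The fallback sets out from 14, which is silylated with t-BuMe2SiCl and imidazole to the neutral and more electrophilic aldehyde F3. Addition of 17 to F3 gives the silylated carbinol F4. Bu4NF then removes the silyl group, from whichever oxygen it sits on after possible migration, and returns to the route at 19.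

**Further compounds**
F1 | step 14 | 8-bromo-penta-O-benzylcatechin-(4α→6)-8-bromo-penta-O-benzylcatechin-(4α→6)-8-bromo-penta-O-benzylepicatechin | c9ccccc9COc1cc(OCc9ccccc9)c2c(c1Br)O[C@H](c4ccc(OCc9ccccc9)c(OCc9ccccc9)c4)[C@@H](OCc9ccccc9)[C@@H]2c1c(OCc9ccccc9)c(Br)c2c(c1OCc9ccccc9)[C@@H](c1c(OCc9ccccc9)c(Br)c3c(c1OCc9ccccc9)C[C@@H](OCc9ccccc9)[C@@H](c4ccc(OCc9ccccc9)c(OCc9ccccc9)c4)O3)[C@H](OCc9ccccc9)[C@@H](c4ccc(OCc9ccccc9)c(OCc9ccccc9)c4)O2
F2 | step 8 | (2R,3S,4S)-8-bromo-6-iodo-3,5,7,3',4'-penta-O-benzyl-4-(2-ethoxyethoxy)catechin | c9ccccc9CO[C@H]1[C@@H](OCCOCC)c2c(OCc9ccccc9)c(I)c(OCc9ccccc9)c(Br)c2O[C@@H]1c1ccc(OCc9ccccc9)c(OCc9ccccc9)c1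
F3 | step 13 | 4,6-bis(benzyloxy)-3,5-dibromo-2-(tert-butyldimethylsilyloxy)benzaldehyde | O=Cc1c(O[Si](C)(C)C(C)(C)C)c(Br)c(OCc9ccccc9)c(Br)c1OCc9ccccc9
F4 | step 13 | O-silylated diaryl carbinol (tert-butyldimethylsilyl ether of the phenol of 19, both carbinol epimers) | CC(C)(C)[Si](C)(C)Oc1c(Br)c(OCc9ccccc9)c(Br)c(OCc9ccccc9)c1C(O)c1c(OCc9ccccc9)c(Br)c2c(c1OCc9ccccc9)[C@@H](c1c(OCc9ccccc9)c(Br)c3c(c1OCc9ccccc9)C[C@@H](OCc9ccccc9)[C@@H](c4ccc(OCc9ccccc9)c(OCc9ccccc9)c4)O3)[C@H](OCc9ccccc9)[C@@H](c4ccc(OCc9ccccc9)c(OCc9ccccc9)c4)O2
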